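Answer two questions about flasks that differ in charged substrate, each stopped at 6.0 min.

| flask | substrate | reagent | free catalyst | remark | time |
|---|---|---|---|---|---|
| Wednesday's | 0.27 M | 2 M | 2 mM | run made earlier |  |
| Saturday's | 1.6 M | 2 M | 2 mM | run made earlier |  |
| south | 0.40 M | 2.00 M | 2.0 mM |  | 6.0 min |
| north | 0.60 M | 2.00 M | 2.0 mM |  | 6.0 min |
| east | 1.0 M | 2.00 M | 2.0 mM |  | 6.0 min |
| north-west | 1.5 M | 2.00 M | 2.0 mM |  | 6.0 min |
| south-east | 2.5 M | 2.00 M | 2.0 mM |  | 6.0 min |

- Wednesday's (time / min: target / %, substrate / %): 0.417: 14.9, 84.6; 1.00: 34.1, 65.7; 2.00: 60.2, 40.1; 3.00: 77.1, 22.3; 4.00: 88.6, 11.4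
- Saturday's (time / min: target / %, substrate / %): 0.417: 4.3, 95.9; 1.00: 9.2, 91.2; 2.00: 16.7, 83.1; 3.00: 22.6, 78.1; 4.00: 27.4, 72.6

(each reading ± 0.3 percentage points)

- "hardly changes" means that all values lie within two and a half points (for a concentration: within two and a half percent of the largest)

* [target] at the end for south, north, east, north-west, south-east, in this order
* the shape of the row from first to last (hardly changes / falls all the way / rises all the way / falls, then rises / rises, then falls)

Start with Saturday's run. Its target grew at 0.165 M min⁻¹ over the first reading and at 0.0768 M min⁻¹ over the last interval, while [substrate] went from 1.6 M to about 1.21 M. The rate fell further than [substrate] did, so read the gap as lost catalyst. Wednesday's first reading gives 0.0965 M min⁻¹, so Saturday's charge is 5.93 times Wednesday's but its early rate is 1.71 times Wednesday's. Take the rate at Saturday's [substrate] as roughly independent of [substrate], and count Saturday's whole fall in rate as lost catalyst.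

Assume that each bit of target costs catalyst in proportion to [substrate] at that moment. The square of [substrate] then falls by a fixed amount per share of catalyst lost. Divide Saturday's fall in that square by the share of rate lost, and read 2.07 M^2. This is the square budget, the estimated fall in the square of [substrate] that uses up the whole catalyst charge, read from scattered readings.

Now hold two amounts against each other: the square of the charge and the budget. By this reckoning, south's charge run to its end costs 7.73% of the catalyst, and Wednesday's costs 3.52%. South-east's square exceeds the budget, so expect its catalyst to go before its substrate. Its total target, at no stated time, is then the charge minus the root of the difference, which I reckon as 0.456 M. East's charge run to its end costs 48.3%, and Saturday's early rate held for 6.0 min, with no catalyst loss counted, comes to 0.990 M, more than south-east's total. So I expect east to end above south-east, and a row that rises, then falls.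

The forecast says 0.38 M, 0.515 M, 0.61 M, 0.565 M, 0.425 M, rises, then falls: “High charges kill the catalyst sooner, so yield drops”. Its south-east value at 6.0 min lies below my total for south-east, which carries no time.

The flasks give 0.375 M, 0.509 M, 0.600 M, 0.568 M and 0.440 M: rises, then falls.

    reagent + catalyst intermediate A → catalyst intermediate B (k = 110 M⁻¹ min⁻¹)
    catalyst intermediate B → catalyst intermediate C (k = 170 min⁻¹)
    substrate + free catalyst ⇌ catalyst intermediate A (K = 2.70 M⁻¹, k = 1600 M⁻¹ min⁻¹)
    substrate + catalyst intermediate B → spent catalyst (k = 0.280 M⁻¹ min⁻¹)
    catalyst intermediate C → free catalyst + target (k = 6700 min⁻¹)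

South-east goes on to 0.546 M of target at 60.0 min, with spent catalyst at >99.9%, against the 0.456 M reckoned from the budget. Put the budget to east: the square of its charge over 2.07 M^2 gives 48.3% of the catalyst lost by the time its substrate is finished. At 60.0 min east holds 0% substrate and 41.0% spent catalyst.

Readings and results were computed on assumed constants, noise included.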